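C1 = CH–O‑isobutyrate, C2/C3 = CH2, C4=C5 = ring alkene (C15 on C4), C6 = lactone CH–O, C7 = ring‑fusion CH, C8 = butenolide CH–O, C9=C10 = butenolide alkene, C14 = butenolide C=O, C11/C12/C13 = α‑carbon, C=O and =CH2 of the methylene lactone.
25 comes from 24 by late allylic C15–H oxidation. 24 comes from the acyclic allenyl enal 21 and ClCO2Me by cutting C6–C7 and C11–C12; the O6–C12 acyl bond closes in the same flask.
Enabling feature: C7–C11(=C13H2) is a terminal allene in disguise. Its central carbon C11 takes the carbonyl carbon C12, C7 becomes the γ‑carbon of an allylmetal next to stereocentre C8, and C6 is an enal carbon. The preformed butenolide ring (O8, C8, C9, C10, C14) and the Z C4=C5 alkene leave only C1–C3 flexible in the tether.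
21 comes from butenolide 14 by isobutyrylation, conversion of the propargylic alcohol to the allene, and oxidation at C6. 14 comes from iodoacrylate 9 and ynal 12 (C8–C9, then O8–C14). 9 comes from aldehyde 5 (made from nerol) and methyl propiolate (C1–C10).
Ring order: the butenolide ring first (step 7), then the ten‑membered carbocycle and the α‑methylene‑γ‑lactone ring together (step 13).

Key step: step 13

Remark on the chemistry: for the chiral catalysts of steps 4 and 7, the antipode assumed is the one that opens the Re face of aldehyde 5 and of ynal 12 respectively. Both antipodes are accessible.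

Step 1
Reactants: 1 nerol
Product: 2 neryl tert‑butyldimethylsilyl ether
Conditions: TBSCl, imidazole, CH2Cl2, 0 °C to rt
Reagents that add atoms: tert‑butyldimethylsilyl chloride CC(C)(C)[Si](C)(C)Cl
Why: Silyl ether protection of the primary allylic alcohol; the Z C4=C5 alkene of the target is bought with nerol and no stereocentre is formed.

Step 2
Reactants: 2 neryl tert‑butyldimethylsilyl ether
Product: 3 6,7‑epoxyneryl TBS ether (racemic at the epoxide carbon)
Conditions: mCPBA (1.0 equiv), CH2Cl2, -10 °C
Reagents that add atoms: 3‑chloroperoxybenzoic acid O=C(OO)c1cccc(Cl)c1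
Why: Prilezhaev epoxidation takes the more electron‑rich remote trisubstituted alkene because C4=C5 is deactivated by the allylic oxygen; the racemic epoxide stereocentre is destroyed in step 3.

Step 3
Reactants: 3 6,7‑epoxyneryl TBS ether
Product: 5 (4Z)‑6‑(tert‑butyldimethylsilyloxy)‑4‑methylhex‑4‑enal, via vicinal diol 4 (not isolated)
Conditions: H5IO6 (1.2 equiv), THF/H2O, 0 °C
Reagents that add atoms: none
Why: Acid‑promoted epoxide hydrolysis followed by Malaprade glycol cleavage in one flask releases acetone and the C1 aldehyde without touching the silyl ether or the alkene geometry.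

Step 4
Reactants: 5 (4Z)‑6‑(tert‑butyldimethylsilyloxy)‑4‑methylhex‑4‑enal; 6 methyl propiolate
Product: 9 methyl (2Z)‑2‑[(1S,4Z)‑6‑(tert‑butyldimethylsilyloxy)‑1‑hydroxy‑4‑methylhex‑4‑en‑1‑yl]‑3‑iodoprop‑2‑enoate, via silyl iodoallenolate 7 (not isolated), via O‑trimethylsilyl adduct 8 (not isolated)
Conditions: TMSI (1.2 equiv), B‑(o‑tolyl)oxazaborolidinium triflimide from α,α‑diphenylprolinol (20 mol %), CH2Cl2, -78 °C; then aq. citric acid, MeOH, 0 °C
Reagents that add atoms: iodotrimethylsilane C[Si](C)(C)I
Why: Catalytic asymmetric three‑component iodo‑aldol (β‑iodo Morita–Baylis–Hillman) reaction, in which TMSI adds to the propiolate and allenolate 7 attacks the Re face of the boron‑bound aldehyde, so the catalyst sets C1 (S) and the kinetic addition places iodine cis to the ester.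

Step 5
Reactants: 10 but‑2‑yne‑1,4‑diol
Product: 11 4‑(triethylsilyloxy)but‑2‑yn‑1‑ol
Conditions: TESCl (1.0 equiv), imidazole, DMF, 0 °C
Reagents that add atoms: chlorotriethylsilane CC[Si](Cl)(CC)CC
Why: Statistical monosilylation of the symmetrical diol (silyl ether protection); diol and bis‑ether are removed by chromatography.

Step 6
Reactants: 11 4‑(triethylsilyloxy)but‑2‑yn‑1‑ol
Product: 12 4‑(triethylsilyloxy)but‑2‑ynal
Conditions: MnO2 (activated), CH2Cl2, rt
Reagents that add atoms: none
Why: MnO2 oxidation of a propargylic alcohol stops at the ynal.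

Step 7
Reactants: 9 iodoacrylate; 12 4‑(triethylsilyloxy)but‑2‑ynal
Product: 14 (5R)‑3‑[(1S,4Z)‑6‑(tert‑butyldimethylsilyloxy)‑1‑hydroxy‑4‑methylhex‑4‑en‑1‑yl]‑5‑[3‑(triethylsilyloxy)prop‑1‑yn‑1‑yl]furan‑2(5H)‑one, via hydroxy enoate 13 (not isolated)
Conditions: CrCl2 (10 mol %), chiral 4‑isopropyl‑2‑[2‑(methanesulfonamido)phenyl]oxazoline ligand (11 mol %), proton sponge (11 mol %), NiCl2(2,9‑dimethyl‑1,10‑phenanthroline) (2 mol %), Mn (2 equiv), Cp2ZrCl2 (1.1 equiv), LiCl, MeCN, rt; then aq. citric acid
Reagents that add atoms: none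
Why: Catalytic asymmetric Nozaki–Hiyama–Kishi coupling, in which the alkenylchromium keeps its geometry and adds to the Re face of 12 inside the chiral sulfonamide–chromium complex, so C8 (R) is set independently of remote C1, and the hydroxyl group cis to the ester lactonises to the butenolide.

Step 8
Reactants: 14 butenolide alcohol
Product: 15 C1 isobutyrate of 14
Conditions: (i‑PrCO)2O, DMAP (cat.), pyridine, CH2Cl2, -10 °C
Reagents that add atoms: isobutyric anhydride CC(C)C(=O)OC(=O)C(C)C
Why: Nucleophile‑catalysed acylation of the only free hydroxyl group with retention at C1; low temperature and short contact should avoid deprotonation at C8.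

Step 9
Reactants: 15 isobutyrate
Product: 16 (5R)‑5‑(3‑hydroxyprop‑1‑yn‑1‑yl)butenolide isobutyrate (C6 still OTBS)
Conditions: PPTS (0.1 equiv), MeOH/CH2Cl2, 0 °C
Reagents that add atoms: none
Why: Acid‑catalysed methanolysis cleaves the triethylsilyl ether much faster than the TBS ether (selective silyl ether deprotection).

Step 10
Reactants: 16 propargylic alcohol
Product: 19 (5S)‑5‑(propa‑1,2‑dien‑1‑yl)butenolide isobutyrate (C6 OTBS; same spatial arrangement at C8), via propargylic sulfonylhydrazine 17 (not isolated), via propargylic diazene 18 (not isolated)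
Conditions: PPh3, DEAD, 2‑nitrobenzenesulfonylhydrazide, THF, -15 °C to rt
Reagents that add atoms: none
Why: Myers allene synthesis, that is Mitsunobu displacement of the primary propargylic alcohol, loss of sulfinic acid and retro‑ene loss of N2 from 18, delivers hydrogen to C7 under neutral conditions, so C8 and the base‑sensitive butenolide stay untouched.

Step 11
Reactants: 19 allenyl butenolide TBS ether
Product: 20 allenyl butenolide allylic alcohol
Conditions: HF·pyridine, pyridine, THF, 0 °C
Reagents that add atoms: none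
Why: Fluoride‑mediated desilylation in a buffered acidic medium spares both esters, the allene and the acidic C8–H.

Step 12
Reactants: 20 allylic alcohol
Product: 21 (Z)‑enal with γ‑allenyl butenolide and C1 isobutyrate
Conditions: MnO2 (activated), CH2Cl2, rt
Reagents that add atoms: none
Why: Neutral heterogeneous MnO2 oxidation of the primary allylic alcohol should give the enal without Z to E isomerisation.

Step 13
Reactants: 21 allenyl enal
Product: 24 15‑deoxy target (1S,6R,7S,8R)‑bis‑lactone, via allylindium species 22 (not isolated), via ten‑membered hydroxy ester 23 (not isolated)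
Conditions: Pd2(dba)3 (2.5 mol %), P(2‑furyl)3 (10 mol %), In powder (2 equiv), ClCO2Me (2 equiv), DMF, 35 °C, 21 added over 12 h (final 2 mM); then PPTS (cat.), CH2Cl2, rt
Reagents that add atoms: methyl chloroformate COC(=O)Cl
Why: Proposed new method: zerovalent palladium inserts into the C–Cl bond of ClCO2Me, the methoxycarbonyl–palladium species adds across the terminal allene with the carbonyl carbon going to the central carbon (C11–C12), indium reduces the resulting 2‑(methoxycarbonyl)‑π‑allylpalladium to the fluxional allylindium 22, this adds through its substituted γ‑carbon C7 to the tethered enal (C6–C7), and the C6 alkoxide then expels methoxide from C12. The closest known reaction types are the palladium/indium arylative cyclisation of allenyl aldehydes, the palladium‑catalysed acylmetalation of allenes with acid chlorides, and the chromium‑ or zinc‑mediated closure of ten‑membered germacranolide rings from ω‑formyl 2‑(bromomethyl)enoates; new here are the chloroformate as electrophile and the medium ring. The ten‑membered carbocycle closes by intramolecular carbonyl allylation through a six‑membered chair (indium bridging O6 and C13), and the lactone closes by 5‑exo‑trig acyl substitution. C7 is controlled by C8, because allylic 1,3‑strain against the C11 ester holds H8 in the alkene plane and the aldehyde reaches C7 anti to the C8–C9 bond on the face flanked by O8; C6 is controlled by the chair, in which the allylindium isomer with C8 trans to C13 and the equatorial C5 alkenyl group give the anti adduct, that is the trans‑fused lactone. The step needs oxidative addition to the acyl chloride before the C8–O and C1–O allylic esters, secured by keeping ClCO2Me in excess over slowly added 21 so that palladium rests as the divalent acyl complex. It also needs ring closure before oligomerisation or 1,4‑elimination of the lactone carboxylate, secured by the rigid butenolide ring, the Z C4=C5 alkene and pseudo‑high dilution.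

Step 14
Reactants: 24 15‑deoxy target
Product: 25 target CNP0322767.4
Conditions: SeO2 (0.3 equiv), t‑BuOOH (2 equiv), CH2Cl2, 0 °C to rt
Reagents that add atoms: selenium dioxide O=[Se]=O; tert‑butyl hydroperoxide CC(C)(C)OO
Why: Riley allylic oxidation (ene reaction, then [2,3]‑sigmatropic shift) attacks the only electron‑rich alkene C4=C5 and should oxidise the methyl group trans to C6 (E rule), as known for germacranolide methyl groups; no stereocentre is formed.

Compound list
1 | nerol | CC(C)=CCC/C(C)=C\CO | starting material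
2 | neryl TBS ether | CC(C)=CCC/C(C)=C\CO[Si](C)(C)C(C)(C)C | intermediate
3 | 6,7‑epoxyneryl TBS ether (racemic epoxide) | CC1(C)OC1CC/C(C)=C\CO[Si](C)(C)C(C)(C)C | intermediate
4 | 6,7‑diol from 3 (not isolated) | CC(C)(O)C(O)CC/C(C)=C\CO[Si](C)(C)C(C)(C)C | intermediate
5 | (4Z)‑6‑(TBS‑oxy)‑4‑methylhex‑4‑enal | O=CCC/C(C)=C\CO[Si](C)(C)C(C)(C)C | intermediate
6 | methyl propiolate | C#CC(=O)OC | starting material
7 | 3‑iodo‑1‑methoxy‑1‑(trimethylsilyloxy)allene (not isolated) | IC=C=C(OC)O[Si](C)(C)C | intermediate
8 | O‑trimethylsilyl ether of 9 (not isolated) | COC(=O)/C(=C\I)[C@@H](O[Si](C)(C)C)CC/C(C)=C\CO[Si](C)(C)C(C)(C)C | intermediate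
9 | (Z)‑β‑iodo hydroxy ester, C1 (S) | COC(=O)/C(=C\I)[C@@H](O)CC/C(C)=C\CO[Si](C)(C)C(C)(C)C | intermediate
10 | but‑2‑yne‑1,4‑diol | OCC#CCO | starting material
11 | 4‑(triethylsilyloxy)but‑2‑yn‑1‑ol | OCC#CCO[Si](CC)(CC)CC | intermediate
12 | 4‑(triethylsilyloxy)but‑2‑ynal | O=CC#CCO[Si](CC)(CC)CC | intermediate
13 | (Z)‑γ‑hydroxy enoate, C1 (S), C8 (R) (not isolated) | COC(=O)/C(=C\[C@@H](O)C#CCO[Si](CC)(CC)CC)[C@@H](O)CC/C(C)=C\CO[Si](C)(C)C(C)(C)C | intermediate
14 | γ‑alkynyl butenolide alcohol, C1 (S), C8 (R) | CC(C)(C)[Si](C)(C)OC/C=C(/C)CC[C@H](O)C1=C[C@H](C#CCO[Si](CC)(CC)CC)OC1=O | intermediate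
15 | C1 isobutyrate of 14 | CC(C)(C)[Si](C)(C)OC/C=C(/C)CC[C@H](OC(=O)C(C)C)C1=C[C@H](C#CCO[Si](CC)(CC)CC)OC1=O | intermediate
16 | propargylic alcohol | CC(C)(C)[Si](C)(C)OC/C=C(/C)CC[C@H](OC(=O)C(C)C)C1=C[C@H](C#CCO)OC1=O | intermediate
17 | N‑propargyl‑N‑(2‑nitrobenzenesulfonyl)hydrazine (not isolated) | CC(C)(C)[Si](C)(C)OC/C=C(/C)CC[C@H](OC(=O)C(C)C)C1=C[C@H](C#CCN(N)S(=O)(=O)c2ccccc2[N+](=O)[O-])OC1=O | intermediate
18 | propargylic diazene (not isolated) | CC(C)(C)[Si](C)(C)OC/C=C(/C)CC[C@H](OC(=O)C(C)C)C1=C[C@H](C#CCN=N)OC1=O | intermediate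
19 | γ‑allenyl butenolide, C6 OTBS | CC(C)(C)[Si](C)(C)OC/C=C(/C)CC[C@H](OC(=O)C(C)C)C1=C[C@H](C=C=C)OC1=O | intermediate
20 | γ‑allenyl butenolide, C6 OH | OC/C=C(/C)CC[C@H](OC(=O)C(C)C)C1=C[C@H](C=C=C)OC1=O | intermediate
21 | allenyl (Z)‑enal | O=C/C=C(/C)CC[C@H](OC(=O)C(C)C)C1=C[C@H](C=C=C)OC1=O | intermediate
22 | 2‑(methoxycarbonyl)allylindium, drawn as the dichloride, fluxional alkene (not isolated) | O=C/C=C(/C)CC[C@H](OC(=O)C(C)C)C1=C[C@H](C=C(C[In](Cl)Cl)C(=O)OC)OC1=O | intermediate
23 | ten‑membered hydroxy ester (1S,6R,7S,8R) (not isolated) | C=C(C(=O)OC)[C@H]1[C@H](O)/C=C(/C)CC[C@H](OC(=O)C(C)C)C2=C[C@H]1OC2=O | intermediate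
24 | 15‑deoxy target (1S,6R,7S,8R) | C=C1C(=O)O[C@@H]2/C=C(/C)CC[C@H](OC(=O)C(C)C)C3=C[C@@H](OC3=O)[C@@H]12 | intermediate
25 | CNP0322767.4 | C=C1C(=O)O[C@@H]2/C=C(/CO)CC[C@H](OC(=O)C(C)C)C3=C[C@@H](OC3=O)[C@@H]12 | target

Total step count: 14. Longest linear sequence: 12 steps (steps 1–4 and 7–14).

Steps most likely to fail

1. Step 13 (Proposed new method).
- What may go wrong:
  - ionisation of the allenylic C8–O bond or of the C1 ester by zerovalent palladium;
  - 1,4‑elimination of the lactone carboxylate from the allylindium;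
  - reaction through the allylindium isomer with C8 cis to C13, which would lead to the cis‑fused lactone;
  - oligomerisation instead of medium‑ring closure.
- Fallback with known chemistry, from 16 back to 24:
  - Hydroxyl‑directed trans‑hydrostannation of the alkyne ([Cp*RuCl]4, Bu3SnH, CH2Cl2) gives the alkenylstannane F1, with tin on C11 and cis to C8.
  - Stereoretentive oxidative methoxycarbonylation (Pd(OAc)2, Ph3As, 1,4‑benzoquinone, CO, MeOH) gives the 2‑(hydroxymethyl)enoate F2, so C11–C12 is made first and separately.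
  - Appel bromination (CBr4, PPh3) gives the allylic bromide F3.
  - HF·pyridine frees the allylic alcohol F4, and MnO2 gives the bromo enal F5.
  - CrCl2 in THF/DMF at high dilution closes C6–C7 by intramolecular Nozaki–Hiyama allylation, the reaction type that has closed ten‑membered germacranolide rings, and the alkoxide lactonises to 24.

2. Step 7.
- What may go wrong: poor facial selectivity at the small, linear ynal; loss of alkene geometry in the β‑chromio acrylate; epimerisation at the acidic C8–H during work‑up.
- Fallback, from 9 back to 14: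
  - Reductive carbonylation of the alkenyl iodide (Pd(PPh3)4, CO, Bu3SnH, THF) gives the Z 4‑oxo‑enoate F6.
  - Zinc–ProPhenol‑catalysed asymmetric addition of triethyl(prop‑2‑yn‑1‑yloxy)silane (Me2Zn, toluene) to this conjugated aldehyde sets C8 through another bond (C7–C8 instead of C8–C9) and another catalyst.
  - The zinc alkoxide lactonises to 14.

3. Step 14.
- What may go wrong: competing attack at the ring methylene C3; stalling at partial conversion; over‑oxidation of the allylic alcohol.
- Fallback, from 24 back to 25: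
  - The oxidation is driven through to one oxidation level higher with stoichiometric SeO2 (dioxane, 60 °C), which gives the conjugated C15 aldehyde F7. This can be separated from C3‑oxidised material.
  - Luche reduction (NaBH4, CeCl3·7H2O, MeOH, -78 °C) returns the primary allylic alcohol 25 without conjugate reduction of the methylene lactone.

Further compounds
F1 | step 13 | (Z)‑alkenylstannane, tin on C11 cis to C8 | CC(C)(C)[Si](C)(C)OC/C=C(/C)CC[C@H](OC(=O)C(C)C)C1=C[C@H](/C=C(/CO)[Sn](CCCC)(CCCC)CCCC)OC1=O
F2 | step 13 | 2‑(hydroxymethyl)enoate, ester cis to C8 | CC(C)(C)[Si](C)(C)OC/C=C(/C)CC[C@H](OC(=O)C(C)C)C1=C[C@H](/C=C(/CO)C(=O)OC)OC1=O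
F3 | step 13 | 2‑(bromomethyl)enoate, C6 OTBS | CC(C)(C)[Si](C)(C)OC/C=C(/C)CC[C@H](OC(=O)C(C)C)C1=C[C@H](/C=C(/CBr)C(=O)OC)OC1=O
F4 | step 13 | 2‑(bromomethyl)enoate, C6 OH | OC/C=C(/C)CC[C@H](OC(=O)C(C)C)C1=C[C@H](/C=C(/CBr)C(=O)OC)OC1=O
F5 | step 13 | bromo enal | O=C/C=C(/C)CC[C@H](OC(=O)C(C)C)C1=C[C@H](/C=C(/CBr)C(=O)OC)OC1=O
F6 | step 7 | (Z)‑4‑oxo‑enoate, C1 (S) | COC(=O)/C(=C\C=O)[C@@H](O)CC/C(C)=C\CO[Si](C)(C)C(C)(C)C
F7 | step 14 | C15 aldehyde of the target | C=C1C(=O)O[C@@H]2/C=C(/C=O)CC[C@H](OC(=O)C(C)C)C3=C[C@@H](OC3=O)[C@@H]12
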